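**Retrosynthetic overview**
- Feature: ring A is a phloroglucinol whose oxygens O1 (on C8a), O5 (on C5) and O7 (on C7) have different fates. The prenyl group on C8 sits between C8a–O1 and C7–O7. A vinylketene/ynol ether benzannulation delivers exactly this 1-hydroxy-2-alkyl-3-siloxy-5-alkoxy benzene.
- Ring A is made first. A 3-(methoxymethoxy)cyclobutenone and a prenyl-substituted triisopropylsiloxyalkyne are fused thermally (bonds C8a–C8, C7–C6, C8a–C4a). This gives a tetrasubstituted benzene in which only O1 is free.
- C4 and C3 follow: chelation-directed formylation at the single open ortho carbon (C4a), addition of a MOMOCH2 anion, and oxidation to the ω-oxygenated acetophenone.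
- Ring C is made last, and ring B is bought as protocatechuic acid. The sequence is O1-aroylation, Baker–Venkataraman shift (C3–C2), then acid closure of O1–C2 with loss of all MOM groups while the O7–TIPS ether shields the prenyl group. Fluoride then frees O7.

Key step: step 4

Assumption: 3-ethoxycyclobutenone, ethyl 4-methylpent-3-enoate and (tributylstannyl)methanol are taken as catalogue compounds; flavone numbering is used for ring A atoms throughout, and the target has no stereocentre.

**Step 1**
Reactants: 1 3-ethoxycyclobut-2-en-1-one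
Product: 2 cyclobutane-1,3-dione (tautomer: 3-hydroxycyclobut-2-en-1-one)
Conditions: 2 M aq HCl, 0 °C → rt; cold concentration, crystallisation
Reagents that add atoms: water, O
Why: Acid hydrolysis of a vinylogous ester (water adds at C3, ethanol leaves) should give the crystalline, strongly acidic dione, which is used promptly because it does not keep.

**Step 2**
Reactants: 2 cyclobutane-1,3-dione
Product: 3 3-(methoxymethoxy)cyclobut-2-en-1-one
Conditions: MOMCl, iPr2NEt, CH2Cl2, −20 → 0 °C; Et3N-deactivated silica
Reagents that add atoms: chloromethyl methyl ether, COCCl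
Why: O-alkylation of the delocalised 1,3-dione anion by the hard, oxocarbenium-like electrophile MOMCl goes on oxygen, as with tetronic acids and cyclic 1,3-diones, and the moisture-sensitive vinylogous acylal is handled only under neutral anhydrous conditions.

**Step 3**
Reactants: 4 ethyl 4-methylpent-3-enoate; 5 triisopropylsilyl chloride
Product: 8 triisopropyl[(5-methylhex-4-en-1-yn-1-yl)oxy]silane, via lithium dibromoenolate 6 (not isolated), via lithium ynolate 7 (not isolated)
Conditions: CH2Br2, lithium 2,2,6,6-tetramethylpiperidide (LiTMP), THF, −78 °C, then 4; LiN(SiMe3)2, −78 °C; n-BuLi, −78 °C → rt; 5, −78 → 0 °C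
Reagents that add atoms: dibromomethane, BrCBr
Why: This is a Kowalski ester homologation stopped at the ynolate: LiCHBr2 adds to the ester, base converts the adduct into 6, bromine–lithium exchange triggers 1,2-migration of the prenyl group to the carbenoid carbon to give 7, and the bulky silyl chloride traps 7 on oxygen rather than on carbon.

**Step 4**
Reactants: 3 3-(methoxymethoxy)cyclobut-2-en-1-one; 8 triisopropyl[(5-methylhex-4-en-1-yn-1-yl)oxy]silane
Product: 13 5-(methoxymethoxy)-2-(3-methylbut-2-en-1-yl)-3-[(triisopropylsilyl)oxy]phenol, via vinylketene 9 (not isolated), via vinylcyclobutenone 10 (not isolated), via dienylketene 11 (not isolated), via cyclohexadienone 12 (not isolated)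
Conditions: 8 (1.3 equiv), 2,6-di-tert-butyl-4-methylpyridine (0.1 equiv), toluene, 110 °C, slow addition of 3, Ar
Reagents that add atoms: none
Why: Danheiser benzannulation: heat cleaves the C1–C4 bond of 3 in a conrotatory four-electron electrocyclic opening to vinylketene 9, whose electrophilic ketene carbon is attacked by the prenyl-bearing carbon of the oxygen-polarised alkyne 8 in a regiospecific (2+2) cycloaddition that gives 10 and forms C8a–C8 and C7–C6. Compound 10 reopens by a second four-electron process to dienylketene 11, ring A closes by a six-electron disrotatory electrocyclisation joining the ketene carbon to the terminal CH2 (C8a–C4a), and dienone 12 tautomerises irreversibly to phenol 13. The closest known reaction type is the thermal benzannulation of alkyl-substituted cyclobutenones with triisopropylsiloxyalkynes to resorcinol monosilyl ethers, and the only variation here is the oxygen substituent on C3 of the four-membered ring. No stereocentre survives, since the sp3 ring carbon of 10 forms racemic and is erased on reopening. The selectivity required is the orientation of the (2+2) step, which the donor oxygen of the alkyne fixes, so that prenyl lands next to the carbon carrying the only free hydroxyl (future O1) with the siloxy oxygen (future O7) on its other side and the MOM oxygen (future O5) remote. Slow addition of 3 to an excess of 8 keeps the ketene dilute, which holds back its oligomerisation and the acylation of 13, and the hindered pyridine scavenges traces of acid that would protonate 8.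

**Step 5**
Reactants: 13 5-(methoxymethoxy)-2-(3-methylbut-2-en-1-yl)-3-[(triisopropylsilyl)oxy]phenol
Product: 14 2-hydroxy-6-(methoxymethoxy)-3-(3-methylbut-2-en-1-yl)-4-[(triisopropylsilyl)oxy]benzaldehyde
Conditions: MgCl2, Et3N, (CH2O)n, MeCN, reflux; cold dilute HCl work-up
Reagents that add atoms: paraformaldehyde (as formaldehyde), C=O
Why: In the Casnati–Skattebøl ortho-formylation the magnesium phenoxide delivers formaldehyde through a six-membered chelate to an ortho carbon only; because prenyl blocks the other ortho position, the single open one (future C4a) reacts rather than the para carbon (future C6), and a second formaldehyde accepts hydride to give the aldehyde.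

**Step 6**
Reactants: 15 (tributylstannyl)methanol
Product: 16 tributyl[(methoxymethoxy)methyl]stannane
Conditions: MOMCl, iPr2NEt, CH2Cl2, 0 °C → rt
Reagents that add atoms: chloromethyl methyl ether, COCCl
Why: Acetal-forming O-alkylation of an unhindered primary alcohol gives the standard tin precursor of a protected hydroxymethyl anion.

**Step 7**
Reactants: 14 2-hydroxy-6-(methoxymethoxy)-3-(3-methylbut-2-en-1-yl)-4-[(triisopropylsilyl)oxy]benzaldehyde; 16 tributyl[(methoxymethoxy)methyl]stannane
Product: 18 2-[1-hydroxy-2-(methoxymethoxy)ethyl]-3-(methoxymethoxy)-6-(3-methylbut-2-en-1-yl)-5-[(triisopropylsilyl)oxy]phenol (racemic), via (methoxymethoxy)methyllithium 17 (not isolated)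
Conditions: 16 (2.6 equiv), n-BuLi (2.5 equiv), THF, −78 °C; then 14, −78 → −40 °C; aq NH4Cl; crude product carried on
Reagents that add atoms: none
Why: Tin–lithium exchange gives the chelation-stabilised α-alkoxyorganolithium 17, of which one equivalent is spent on the phenol O–H and a second adds 1,2 to the aldehyde; the new carbinol centre forms racemic and needs no control because step 8 removes it.

**Step 8**
Reactants: 18 2-[1-hydroxy-2-(methoxymethoxy)ethyl]-3-(methoxymethoxy)-6-(3-methylbut-2-en-1-yl)-5-[(triisopropylsilyl)oxy]phenol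
Product: 19 1-[2-hydroxy-6-(methoxymethoxy)-3-(3-methylbut-2-en-1-yl)-4-[(triisopropylsilyl)oxy]phenyl]-2-(methoxymethoxy)ethan-1-one
Conditions: activated MnO2 (excess), CH2Cl2, rt
Reagents that add atoms: none
Why: MnO2 oxidation is selective for the activated, electron-rich benzylic alcohol, its neutral heterogeneous conditions leave the alkene, acetals and silyl ether untouched, and the ketone formed is stabilised by the O1–H···O=C hydrogen bond.

**Step 9**
Reactants: 20 3,4-dihydroxybenzoic acid
Product: 21 methoxymethyl 3,4-bis(methoxymethoxy)benzoate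
Conditions: MOMCl (3.5 equiv), iPr2NEt, CH2Cl2–DMF, 0 °C → rt
Reagents that add atoms: chloromethyl methyl ether, COCCl
Why: Exhaustive O-alkylation of the two phenols and the carboxylate with MOMCl masks ring B with the same acid-labile group used on O3 and O5.

**Step 10**
Reactants: 21 methoxymethyl 3,4-bis(methoxymethoxy)benzoate
Product: 22 3,4-bis(methoxymethoxy)benzoic acid
Conditions: LiOH, THF–MeOH–H2O, rt; then 1 M HCl to pH 4, 0 °C
Reagents that add atoms: lithium hydroxide, [Li+].[OH-]
Why: Saponification cleaves the acylal-type MOM ester quickly, whereas the aryl MOM ethers are inert to base and survive the brief, cold, mild acidification.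

**Step 11**
Reactants: 19 1-[2-hydroxy-6-(methoxymethoxy)-3-(3-methylbut-2-en-1-yl)-4-[(triisopropylsilyl)oxy]phenyl]-2-(methoxymethoxy)ethan-1-one; 22 3,4-bis(methoxymethoxy)benzoic acid
Product: 23 2-[(methoxymethoxy)acetyl]-3-(methoxymethoxy)-6-(3-methylbut-2-en-1-yl)-5-[(triisopropylsilyl)oxy]phenyl 3,4-bis(methoxymethoxy)benzoate
Conditions: DCC, DMAP (cat.), CH2Cl2, 0 °C → rt
Reagents that add atoms: none
Why: In the Steglich esterification the DMAP-derived acylpyridinium ion acylates the hindered, hydrogen-bonded O1–H under neutral conditions, which avoids an acid chloride and HCl and so spares the MOM groups.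

**Step 12**
Reactants: 23 2-[(methoxymethoxy)acetyl]-3-(methoxymethoxy)-6-(3-methylbut-2-en-1-yl)-5-[(triisopropylsilyl)oxy]phenyl 3,4-bis(methoxymethoxy)benzoate
Product: 24 1-[3,4-bis(methoxymethoxy)phenyl]-3-[2-hydroxy-6-(methoxymethoxy)-3-(3-methylbut-2-en-1-yl)-4-[(triisopropylsilyl)oxy]phenyl]-2-(methoxymethoxy)propane-1,3-dione (racemic, tautomeric)
Conditions: LiN(SiMe3)2 (3 equiv), THF, −78 → −10 °C; aq NH4Cl
Reagents that add atoms: none
Why: In the Baker–Venkataraman rearrangement the α-alkoxy ketone enolate attacks the neighbouring aryl ester carbonyl through a six-membered transition state and expels the O1 phenoxide, forming C3–C2; the C3 centre is configurationally labile and becomes sp2 in step 13.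

**Step 13**
Reactants: 24 1-[3,4-bis(methoxymethoxy)phenyl]-3-[2-hydroxy-6-(methoxymethoxy)-3-(3-methylbut-2-en-1-yl)-4-[(triisopropylsilyl)oxy]phenyl]-2-(methoxymethoxy)propane-1,3-dione
Product: 25 2-(3,4-dihydroxyphenyl)-3,5-dihydroxy-8-(3-methylbut-2-en-1-yl)-7-[(triisopropylsilyl)oxy]-4H-chromen-4-one
Conditions: 3 M aq HCl, MeOH–THF, 45 °C, Ar
Reagents that add atoms: none
Why: Acid-catalysed cyclodehydration of the o-hydroxyaryl 1,3-diketone (O1–H adds 6-exo-trig to the aroyl carbonyl and water is lost, closing ring C) runs together with acetal methanolysis of the four MOM groups, while the acid-stable aryl TIPS ether on O7 and the ring-bound O1 leave no free hydroxyl beside the prenyl group, so chroman formation is blocked.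

**Step 14**
Reactants: 25 2-(3,4-dihydroxyphenyl)-3,5-dihydroxy-8-(3-methylbut-2-en-1-yl)-7-[(triisopropylsilyl)oxy]-4H-chromen-4-one
Product: 26 8-prenylquercetin, 2-(3,4-dihydroxyphenyl)-3,5,7-trihydroxy-8-(3-methylbut-2-en-1-yl)-4H-chromen-4-one
Conditions: Bu4NF, AcOH, THF, 0 °C, Ar
Reagents that add atoms: none
Why: Fluoride-induced desilylation is fast at 0 °C because O7 is a vinylogous-acid leaving group, and acetic acid buffering under argon prevents base-promoted autoxidation of the catechol and flavonol while remaining too weakly acidic to cyclise the prenyl group.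

**Compound list**
1 | 3-ethoxycyclobut-2-en-1-one | CCOC1=CC(=O)C1 | starting material
2 | cyclobutane-1,3-dione | O=C1CC(=O)C1 | intermediate
3 | 3-(methoxymethoxy)cyclobut-2-en-1-one | COCOC1=CC(=O)C1 | intermediate
4 | ethyl 4-methylpent-3-enoate | CCOC(=O)CC=C(C)C | starting material
5 | triisopropylsilyl chloride | CC(C)[Si](Cl)(C(C)C)C(C)C | starting material
6 | lithium 1,1-dibromo-5-methylhexa-1,4-dien-2-olate | CC(C)=CCC([O-])=C(Br)Br.[Li+] | intermediate
7 | lithium 5-methylhex-4-en-1-yn-1-olate | CC(C)=CCC#C[O-].[Li+] | intermediate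
8 | triisopropyl[(5-methylhex-4-en-1-yn-1-yl)oxy]silane | CC(C)=CCC#CO[Si](C(C)C)(C(C)C)C(C)C | intermediate
9 | 3-(methoxymethoxy)buta-1,3-dien-1-one | C=C(OCOC)C=C=O | intermediate
10 | 4-[1-(methoxymethoxy)ethenyl]-2-(3-methylbut-2-en-1-yl)-3-[(triisopropylsilyl)oxy]cyclobut-2-en-1-one (racemic) | COCOC(=C)C1C(=O)C(CC=C(C)C)=C1O[Si](C(C)C)(C(C)C)C(C)C | intermediate
11 | (3E)-5-(methoxymethoxy)-2-(3-methylbut-2-en-1-yl)-3-[(triisopropylsilyl)oxy]hexa-1,3,5-trien-1-one (ketene and alkoxyvinyl groups cis) | O=C=C(CC=C(C)C)/C(O[Si](C(C)C)(C(C)C)C(C)C)=C\C(=C)OCOC | intermediate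
12 | 5-(methoxymethoxy)-2-(3-methylbut-2-en-1-yl)-3-[(triisopropylsilyl)oxy]cyclohexa-2,4-dien-1-one | O=C1CC(OCOC)=CC(O[Si](C(C)C)(C(C)C)C(C)C)=C1CC=C(C)C | intermediate
13 | 5-(methoxymethoxy)-2-(3-methylbut-2-en-1-yl)-3-[(triisopropylsilyl)oxy]phenol | CC(C)=CCc1c(O)cc(OCOC)cc1O[Si](C(C)C)(C(C)C)C(C)C | intermediate
14 | 2-hydroxy-6-(methoxymethoxy)-3-(3-methylbut-2-en-1-yl)-4-[(triisopropylsilyl)oxy]benzaldehyde | CC(C)=CCc1c(O)c(C=O)c(OCOC)cc1O[Si](C(C)C)(C(C)C)C(C)C | intermediate
15 | (tributylstannyl)methanol | CCCC[Sn](CCCC)(CCCC)CO | starting material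
16 | tributyl[(methoxymethoxy)methyl]stannane | CCCC[Sn](CCCC)(CCCC)COCOC | intermediate
17 | (methoxymethoxy)methyllithium | [Li]COCOC | intermediate
18 | 2-[1-hydroxy-2-(methoxymethoxy)ethyl]-3-(methoxymethoxy)-6-(3-methylbut-2-en-1-yl)-5-[(triisopropylsilyl)oxy]phenol (racemic) | CC(C)=CCc1c(O)c(C(O)COCOC)c(OCOC)cc1O[Si](C(C)C)(C(C)C)C(C)C | intermediate
19 | 1-[2-hydroxy-6-(methoxymethoxy)-3-(3-methylbut-2-en-1-yl)-4-[(triisopropylsilyl)oxy]phenyl]-2-(methoxymethoxy)ethan-1-one | CC(C)=CCc1c(O)c(C(=O)COCOC)c(OCOC)cc1O[Si](C(C)C)(C(C)C)C(C)C | intermediate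
20 | 3,4-dihydroxybenzoic acid | O=C(O)c1ccc(O)c(O)c1 | starting material
21 | methoxymethyl 3,4-bis(methoxymethoxy)benzoate | COCOC(=O)c1ccc(OCOC)c(OCOC)c1 | intermediate
22 | 3,4-bis(methoxymethoxy)benzoic acid | O=C(O)c1ccc(OCOC)c(OCOC)c1 | intermediate
23 | 2-[(methoxymethoxy)acetyl]-3-(methoxymethoxy)-6-(3-methylbut-2-en-1-yl)-5-[(triisopropylsilyl)oxy]phenyl 3,4-bis(methoxymethoxy)benzoate | CC(C)=CCc1c(OC(=O)c2ccc(OCOC)c(OCOC)c2)c(C(=O)COCOC)c(OCOC)cc1O[Si](C(C)C)(C(C)C)C(C)C | intermediate
24 | 1-[3,4-bis(methoxymethoxy)phenyl]-3-[2-hydroxy-6-(methoxymethoxy)-3-(3-methylbut-2-en-1-yl)-4-[(triisopropylsilyl)oxy]phenyl]-2-(methoxymethoxy)propane-1,3-dione (racemic, tautomeric) | CC(C)=CCc1c(O)c(C(=O)C(OCOC)C(=O)c2ccc(OCOC)c(OCOC)c2)c(OCOC)cc1O[Si](C(C)C)(C(C)C)C(C)C | intermediate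
25 | 2-(3,4-dihydroxyphenyl)-3,5-dihydroxy-8-(3-methylbut-2-en-1-yl)-7-[(triisopropylsilyl)oxy]-4H-chromen-4-one | CC(C)=CCc1c(O[Si](C(C)C)(C(C)C)C(C)C)cc(O)c2c(=O)c(O)c(-c3ccc(O)c(O)c3)oc12 | intermediate
26 | 8-prenylquercetin | CC(C)=CCc1c(O)cc(O)c2c(=O)c(O)c(-c3ccc(O)c(O)c3)oc12 | target

**Step count**
Total steps: 14.
Longest linear sequence: 10 steps (1 → 2 → 3 → 13 → 14 → 18 → 19 → 23 → 24 → 25 → 26).

**Steps most likely to fail**

Step 4. The oxygen donor on C3 stabilises the four-membered ring as a vinylogous ester. The first electrocyclic opening may therefore be too slow at temperatures that the acetal-type C3–O–CH2–O linkage tolerates. Loss of that group to traces of acid or water, oligomerisation of the ketene, and acylation of the product phenol by the ketene could then take over.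

In the fallback ring A is bought instead of built. It sets out from triisopropylsilyl chloride 5 and purchased phloroglucinol F1. C-prenylation (prenyl bromide, aq KOH, 0 °C → rt) should give 2-(3-methylbut-2-en-1-yl)benzene-1,3,5-triol F2. One equivalent of MOMCl with iPr2NEt should alkylate preferentially the unflanked hydroxyl para to the prenyl group, giving 5-(methoxymethoxy)-2-(3-methylbut-2-en-1-yl)benzene-1,3-diol F3. One equivalent of 5 (imidazole, DMF) then silylates one of the two remaining hydroxyls, which are equivalent by symmetry. The fallback comes back to the route at 13.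

Step 3. The α-protons of the β,γ-unsaturated ester are unusually acidic. Deprotonation by LiCHBr2 or LiTMP, with drift of the double bond into conjugation, may compete with addition to the carbonyl group. Partial silylation on carbon may also erode the final trapping.

The fallback sets out from ester 4 and reaches the ynolate by oxidising an acetylide rather than by rearrangement. Reduction with iBu2AlH (CH2Cl2, −78 °C) should give 4-methylpent-3-enal F4. Corey–Fuchs olefination (CBr4, PPh3, CH2Cl2, 0 °C) should give 1,1-dibromo-5-methylhexa-1,4-diene F5. n-BuLi (2 equiv, THF, −78 → 0 °C) converts this into (5-methylhex-4-en-1-yn-1-yl)lithium F6. Oxygen transfer from t-BuOOLi (from t-BuOOH and LiN(SiMe3)2, THF, −78 → 0 °C) turns F6 into lithium ynolate 7. There the fallback comes back to the route, and 7 is trapped with 5 as before.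

Step 7. The first equivalent of organolithium turns the substrate into a phenoxide whose aldehyde is strongly deactivated, so addition may stall before the thermally fragile reagent decays. The electron-rich o-hydroxybenzyl alcohol may also lose water on handling.

The fallback sets out from aldehyde 14 and masks O1 for three operations. Allylation (allyl bromide, NaH, THF–DMF, 0 °C) should give 2-(allyloxy)-6-(methoxymethoxy)-3-(3-methylbut-2-en-1-yl)-4-[(triisopropylsilyl)oxy]benzaldehyde F7. Addition of 17 (from 16 and n-BuLi, 1.3 equiv, −78 °C) to the now fully electrophilic aldehyde should give 1-[2-(allyloxy)-6-(methoxymethoxy)-3-(3-methylbut-2-en-1-yl)-4-[(triisopropylsilyl)oxy]phenyl]-2-(methoxymethoxy)ethan-1-ol F8. Dess–Martin periodinane with NaHCO3 should give 1-[2-(allyloxy)-6-(methoxymethoxy)-3-(3-methylbut-2-en-1-yl)-4-[(triisopropylsilyl)oxy]phenyl]-2-(methoxymethoxy)ethan-1-one F9. Allyl transfer to morpholine with Pd(PPh3)4 (THF, rt) then frees O1, and the fallback comes back to the route at 19.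

**Further compounds**
F1 | step 4 | phloroglucinol (benzene-1,3,5-triol, purchased) | Oc1cc(O)cc(O)c1
F2 | step 4 | 2-(3-methylbut-2-en-1-yl)benzene-1,3,5-triol | CC(C)=CCc1c(O)cc(O)cc1O
F3 | step 4 | 5-(methoxymethoxy)-2-(3-methylbut-2-en-1-yl)benzene-1,3-diol | CC(C)=CCc1c(O)cc(OCOC)cc1O
F4 | step 3 | 4-methylpent-3-enal | CC(C)=CCC=O
F5 | step 3 | 1,1-dibromo-5-methylhexa-1,4-diene | CC(C)=CCC=C(Br)Br
F6 | step 3 | (5-methylhex-4-en-1-yn-1-yl)lithium | CC(C)=CCC#C[Li]
F7 | step 7 | 2-(allyloxy)-6-(methoxymethoxy)-3-(3-methylbut-2-en-1-yl)-4-[(triisopropylsilyl)oxy]benzaldehyde | C=CCOc1c(CC=C(C)C)c(O[Si](C(C)C)(C(C)C)C(C)C)cc(OCOC)c1C=O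
F8 | step 7 | 1-[2-(allyloxy)-6-(methoxymethoxy)-3-(3-methylbut-2-en-1-yl)-4-[(triisopropylsilyl)oxy]phenyl]-2-(methoxymethoxy)ethan-1-ol (racemic) | C=CCOc1c(CC=C(C)C)c(O[Si](C(C)C)(C(C)C)C(C)C)cc(OCOC)c1C(O)COCOC
F9 | step 7 | 1-[2-(allyloxy)-6-(methoxymethoxy)-3-(3-methylbut-2-en-1-yl)-4-[(triisopropylsilyl)oxy]phenyl]-2-(methoxymethoxy)ethan-1-one | C=CCOc1c(CC=C(C)C)c(O[Si](C(C)C)(C(C)C)C(C)C)cc(OCOC)c1C(=O)COCOC
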